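**Plan**
- Retrosynthesis: the amino and hydroxy groups go back to a 2,5-dimethoxyquinone and this to a tetramethoxyarene. The C-2 methyl comes from a C-2 ketone, and the two C-1 substituents from enolate alkylations. The octalin is then cut at C-1/C-8a and C-3/C-4 in one [3+3] Michael/aldol annulation.
- Enabling feature: C-8a, C-4a and C-4 of ring B are the β-carbon, α-carbon and carbonyl carbon of a ring-A enal whose α-carbon sits next to the quaternary C-5. C-1, C-2 and C-3 are an acetone unit once C-2 is a ketone.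
- Forward: ring A enal from 2,2-dimethylcyclohexanone; ring B by annulation with tert-butyl acetoacetate; benzyl then methyl at C-1; enone deconjugated to C-4=C-4a; methylenation and hydrogenation; arene to quinone; OMe to OH; OMe to NHR.
- Stereochemistry: C-8a from the amine catalyst in the annulation; C-1 by axial methylation anti to H-8a of the trans-fused enolate; C-2 by hydrogenation anti to the axial C-1 methyl.

Key step: step 3

Remark: locants C-1 to C-8a of the bicyclic intermediates are those of the octahydronaphthalene unit as named in 18; CIP descriptors change along the route only because substituent priorities change.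

**Step 1**
Reactants: 1 2,2-dimethylcyclohexanone; 2 2,4,6-tri(propan-2-yl)benzenesulfonohydrazide
Product: 3 (E)-N'-(2,2-dimethylcyclohexylidene)-2,4,6-tri(propan-2-yl)benzenesulfonohydrazide
Conditions: cat. HCl, MeOH, 23 °C
Reagents that add atoms: none
Why: Acid-catalysed hydrazone formation should give the E isomer, with the sulfonamide nitrogen anti to the quaternary carbon, as the Shapiro precursor.

**Step 2**
Reactants: 3 (E)-N'-(2,2-dimethylcyclohexylidene)-2,4,6-tri(propan-2-yl)benzenesulfonohydrazide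
Product: 5 6,6-dimethylcyclohex-1-ene-1-carbaldehyde, via vinyllithium 4 (not isolated)
Conditions: n-BuLi (2.2 equiv), THF, −78 to 0 °C; then DMF, −78 to 23 °C; aq. NH4Cl
Reagents that add atoms: N,N-dimethylformamide, CN(C)C=O
Why: Shapiro reaction; the only α-CH2 is deprotonated, loss of sulfinate and N2 gives the vinyllithium, and DMF formylates it.

**Step 3**
Reactants: 5 6,6-dimethylcyclohex-1-ene-1-carbaldehyde; 6 tert-butyl 3-oxobutanoate
Product: 9 (4aR,8aS)-5,5-dimethyl-4a,5,6,7,8,8a-hexahydronaphthalen-2(1H)-one, via Michael adduct 7 (not isolated), via bicyclic tert-butyl keto ester 8 (not isolated)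
Conditions: 9-amino-9-deoxy-epi-quinidine or 9-amino-9-deoxy-epi-quinine (20 mol %, whichever delivers 9), 2-fluorobenzoic acid (40 mol %), PhMe, 40 °C; then TsOH·H2O (20 mol %), PhMe, 90 °C
Reagents that add atoms: none
Why: Proposed new method: the primary amine condenses with 5 to an (E)-iminium ion, the enol of 6 adds through C-2 to the β-carbon (C-1/C-8a bond), the acetyl methyl of 7 then condenses with the aldehyde (C-3=C-4 bond), and TsOH cleaves the tert-butyl ester with loss of CO2. The closest known reaction type is the amine-catalysed Michael/aldol cyclohexenone annulation of β-keto esters with β-substituted enals, together with primary-amine iminium activation of α-branched enals. Ring B closes by aldol condensation in the 6-(enolendo)-exo-trig mode. C-8a is set by the catalyst, whose protonated quinuclidine should guide the enol to one face of the iminium ion; the route is written for the pseudoenantiomer that gives (4aR,8aS)-9. C-4a should settle trans under the acid because it is the epimerisable γ-position of the enone. The step needs 1,4- over 1,2-addition, which the neopentyl-like iminium carbon beside the quaternary C-5 should secure.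

**Step 4**
Reactants: 10 1,2,4,5-tetramethoxybenzene
Product: 12 (2,3,5,6-tetramethoxyphenyl)methanol, via aryllithium 11 (not isolated)
Conditions: n-BuLi, TMEDA, THF, 0 °C; then (CH2O)n, 0 to 23 °C
Reagents that add atoms: paraformaldehyde (formaldehyde), C=O
Why: Directed ortho-lithiation at the position flanked by two methoxy groups, followed by hydroxymethylation.

**Step 5**
Reactants: 12 (2,3,5,6-tetramethoxyphenyl)methanol
Product: 13 3-(bromomethyl)-1,2,4,5-tetramethoxybenzene
Conditions: PBr3 (0.4 equiv), Et2O, 0 °C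
Reagents that add atoms: phosphorus tribromide, BrP(Br)Br
Why: Standard conversion of a benzylic alcohol into the bromide.

**Step 6**
Reactants: 9 (4aR,8aS)-5,5-dimethyl-4a,5,6,7,8,8a-hexahydronaphthalen-2(1H)-one; 13 3-(bromomethyl)-1,2,4,5-tetramethoxybenzene
Product: 14 (1R,4aS,8aR)-5,5-dimethyl-1-[(2,3,5,6-tetramethoxyphenyl)methyl]-4a,5,6,7,8,8a-hexahydronaphthalen-2(1H)-one
Conditions: LDA (1.05 equiv), THF, −78 °C; then 13, −78 to −30 °C
Reagents that add atoms: none
Why: Kinetic α'-enolate alkylation of the enone with a reactive benzylic bromide; the C-1 configuration (drawn trans to H-8a) is of no consequence because C-1 is planarised again in step 7.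

**Step 7**
Reactants: 14 (1R,4aS,8aR)-5,5-dimethyl-1-[(2,3,5,6-tetramethoxyphenyl)methyl]-4a,5,6,7,8,8a-hexahydronaphthalen-2(1H)-one
Product: 15 (1S,4aS,8aR)-1,5,5-trimethyl-1-[(2,3,5,6-tetramethoxyphenyl)methyl]-4a,5,6,7,8,8a-hexahydronaphthalen-2(1H)-one
Conditions: LDA (1.2 equiv), THF/DMPU, −78 to −40 °C; then MeI, −78 to 0 °C
Reagents that add atoms: iodomethane, CI
Why: Second α'-alkylation; MeI should enter axially, anti to the axial H-8a of the rigid trans-fused enolate through a chair-like transition state, leaving the methyl trans to H-8a and the benzyl group equatorial.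

**Step 8**
Reactants: 15 (1S,4aS,8aR)-1,5,5-trimethyl-1-[(2,3,5,6-tetramethoxyphenyl)methyl]-4a,5,6,7,8,8a-hexahydronaphthalen-2(1H)-one
Product: 16 (1S,8aR)-1,5,5-trimethyl-1-[(2,3,5,6-tetramethoxyphenyl)methyl]-3,5,6,7,8,8a-hexahydronaphthalen-2(1H)-one
Conditions: KOt-Bu (3 equiv), t-BuOH/THF, 23 °C; inverse quench into cold 10% aq. AcOH
Reagents that add atoms: none
Why: With C-1 quaternary, only γ-deprotonation at C-4a is possible, and kinetic α-protonation of the extended dienolate at C-3 should give the β,γ-unsaturated ketone with the alkene at C-4=C-4a (enone deconjugation).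

**Step 9**
Reactants: 16 (1S,8aR)-1,5,5-trimethyl-1-[(2,3,5,6-tetramethoxyphenyl)methyl]-3,5,6,7,8,8a-hexahydronaphthalen-2(1H)-one
Product: 17 (1S,8aS)-1,5,5-trimethyl-2-methylidene-1-[(2,3,5,6-tetramethoxyphenyl)methyl]-1,2,3,5,6,7,8,8a-octahydronaphthalene
Conditions: Cp2TiMe2 (3 equiv), PhMe/THF, 70 °C, dark
Reagents that add atoms: dimethyltitanocene, C[Ti](C)(C1C=CC=C1)C1C=CC=C1
Why: Petasis methylenation is weakly basic and tolerates hindered, enolisable ketones, so the β,γ-alkene should stay in place.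

**Step 10**
Reactants: 17 (1S,8aS)-1,5,5-trimethyl-2-methylidene-1-[(2,3,5,6-tetramethoxyphenyl)methyl]-1,2,3,5,6,7,8,8a-octahydronaphthalene
Product: 18 3-{[(1R,2S,8aS)-1,2,5,5-tetramethyl-1,2,3,5,6,7,8,8a-octahydronaphthalen-1-yl]methyl}-1,2,4,5-tetramethoxybenzene
Conditions: H2 (1 atm), RhCl(PPh3)3 (10 mol %), PhH/EtOH, 23 °C
Reagents that add atoms: none
Why: Homogeneous hydrogenation should reduce the 1,1-disubstituted alkene and spare the hindered trisubstituted one; hydrogen should add to the face opposite the axial C-1 methyl, placing the new C-2 methyl equatorial and cis to it.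

**Step 11**
Reactants: 18 3-{[(1R,2S,8aS)-1,2,5,5-tetramethyl-1,2,3,5,6,7,8,8a-octahydronaphthalen-1-yl]methyl}-1,2,4,5-tetramethoxybenzene
Product: 19 2,5-dimethoxy-3-{[(1R,2S,8aS)-1,2,5,5-tetramethyl-1,2,3,5,6,7,8,8a-octahydronaphthalen-1-yl]methyl}cyclohexa-2,5-diene-1,4-dione
Conditions: (NH4)2Ce(NO3)6 (2.5 equiv), MeCN/H2O, 0 °C
Reagents that add atoms: water, O
Why: Oxidative demethylation of the 1,2,4,5-tetraoxygenated arene to the para-quinone; the electron-rich arene should be oxidised faster than the hindered alkene.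

**Step 12**
Reactants: 19 2,5-dimethoxy-3-{[(1R,2S,8aS)-1,2,5,5-tetramethyl-1,2,3,5,6,7,8,8a-octahydronaphthalen-1-yl]methyl}cyclohexa-2,5-diene-1,4-dione
Product: 20 2-hydroxy-5-methoxy-3-{[(1R,2S,8aS)-1,2,5,5-tetramethyl-1,2,3,5,6,7,8,8a-octahydronaphthalen-1-yl]methyl}cyclohexa-2,5-diene-1,4-dione
Conditions: 2 M aq. KOH, MeOH, 23 °C; then 1 M HCl
Reagents that add atoms: potassium hydroxide, [K+].[OH-]
Why: Regioselective saponification of the vinylogous ester next to the alkyl group, as established for 3-alkyl-2,5-dimethoxybenzoquinones; the hydroxyquinone anion formed resists a second hydrolysis.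

**Step 13**
Reactants: 20 2-hydroxy-5-methoxy-3-{[(1R,2S,8aS)-1,2,5,5-tetramethyl-1,2,3,5,6,7,8,8a-octahydronaphthalen-1-yl]methyl}cyclohexa-2,5-diene-1,4-dione; 21 3-methylbutan-1-amine
Product: 22 nakijiquinone M, 2-hydroxy-5-[(3-methylbutyl)amino]-3-{[(1R,2S,8aS)-1,2,5,5-tetramethyl-1,2,3,5,6,7,8,8a-octahydronaphthalen-1-yl]methyl}cyclohexa-2,5-diene-1,4-dione
Conditions: 21 (3 equiv), EtOH, 23 °C; dilute acid wash
Reagents that add atoms: none
Why: Addition–elimination of the primary amine at C-5 turns the remaining vinylogous ester into the vinylogous amide, the usual last step for amino-hydroxyquinones of this class.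

**Compound list**
1 | 2,2-dimethylcyclohexanone | CC1(C)CCCCC1=O | starting material
2 | 2,4,6-tri(propan-2-yl)benzenesulfonohydrazide | CC(C)c1cc(C(C)C)c(S(=O)(=O)NN)c(C(C)C)c1 | starting material
3 | (E)-N'-(2,2-dimethylcyclohexylidene)-2,4,6-tri(propan-2-yl)benzenesulfonohydrazide | CC(C)c1cc(C(C)C)c(S(=O)(=O)N/N=C2\CCCCC2(C)C)c(C(C)C)c1 | intermediate
4 | (6,6-dimethylcyclohex-1-en-1-yl)lithium | [Li]C1=CCCCC1(C)C | intermediate
5 | 6,6-dimethylcyclohex-1-ene-1-carbaldehyde | O=CC1=CCCCC1(C)C | intermediate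
6 | tert-butyl 3-oxobutanoate | CC(=O)CC(=O)OC(C)(C)C | starting material
7 | tert-butyl 2-[(1R)-2-formyl-3,3-dimethylcyclohexyl]-3-oxobutanoate (other centres as mixtures) | CC(=O)C(C(=O)OC(C)(C)C)[C@@H]1CCCC(C)(C)C1C=O | intermediate
8 | tert-butyl (4aS,8aR)-5,5-dimethyl-2-oxo-1,2,4a,5,6,7,8,8a-octahydronaphthalene-1-carboxylate (C-1 epimers) | O=C1C=C[C@@H]2C(C)(C)CCC[C@H]2C1C(=O)OC(C)(C)C | intermediate
9 | (4aR,8aS)-5,5-dimethyl-4a,5,6,7,8,8a-hexahydronaphthalen-2(1H)-one | O=C1C=C[C@@H]2C(C)(C)CCC[C@H]2C1 | intermediate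
10 | 1,2,4,5-tetramethoxybenzene | COc1cc(OC)c(OC)cc1OC | starting material
11 | (2,3,5,6-tetramethoxyphenyl)lithium | [Li]c1c(OC)c(OC)cc(OC)c1OC | intermediate
12 | (2,3,5,6-tetramethoxyphenyl)methanol | OCc1c(OC)c(OC)cc(OC)c1OC | intermediate
13 | 3-(bromomethyl)-1,2,4,5-tetramethoxybenzene | BrCc1c(OC)c(OC)cc(OC)c1OC | intermediate
14 | (1R,4aS,8aR)-5,5-dimethyl-1-[(2,3,5,6-tetramethoxyphenyl)methyl]-4a,5,6,7,8,8a-hexahydronaphthalen-2(1H)-one | COc1cc(OC)c(OC)c(C[C@@H]2[C@@H]3CCCC(C)(C)[C@H]3C=CC2=O)c1OC | intermediate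
15 | (1S,4aS,8aR)-1,5,5-trimethyl-1-[(2,3,5,6-tetramethoxyphenyl)methyl]-4a,5,6,7,8,8a-hexahydronaphthalen-2(1H)-one | COc1cc(OC)c(OC)c(C[C@@]2(C)[C@@H]3CCCC(C)(C)[C@H]3C=CC2=O)c1OC | intermediate
16 | (1S,8aR)-1,5,5-trimethyl-1-[(2,3,5,6-tetramethoxyphenyl)methyl]-3,5,6,7,8,8a-hexahydronaphthalen-2(1H)-one | COc1cc(OC)c(OC)c(C[C@@]2(C)[C@@H]3CCCC(C)(C)C3=CCC2=O)c1OC | intermediate
17 | (1S,8aS)-1,5,5-trimethyl-2-methylidene-1-[(2,3,5,6-tetramethoxyphenyl)methyl]-1,2,3,5,6,7,8,8a-octahydronaphthalene | COc1cc(OC)c(OC)c(C[C@@]2(C)[C@@H]3CCCC(C)(C)C3=CCC2=C)c1OC | intermediate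
18 | 3-{[(1R,2S,8aS)-1,2,5,5-tetramethyl-1,2,3,5,6,7,8,8a-octahydronaphthalen-1-yl]methyl}-1,2,4,5-tetramethoxybenzene | COc1cc(OC)c(OC)c(C[C@@]2(C)[C@@H]3CCCC(C)(C)C3=CC[C@@H]2C)c1OC | intermediate
19 | 2,5-dimethoxy-3-{[(1R,2S,8aS)-1,2,5,5-tetramethyl-1,2,3,5,6,7,8,8a-octahydronaphthalen-1-yl]methyl}cyclohexa-2,5-diene-1,4-dione | COC1=CC(=O)C(OC)=C(C[C@@]2(C)[C@@H]3CCCC(C)(C)C3=CC[C@@H]2C)C1=O | intermediate
20 | 2-hydroxy-5-methoxy-3-{[(1R,2S,8aS)-1,2,5,5-tetramethyl-1,2,3,5,6,7,8,8a-octahydronaphthalen-1-yl]methyl}cyclohexa-2,5-diene-1,4-dione | COC1=CC(=O)C(O)=C(C[C@@]2(C)[C@@H]3CCCC(C)(C)C3=CC[C@@H]2C)C1=O | intermediate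
21 | 3-methylbutan-1-amine | CC(C)CCN | starting material
22 | nakijiquinone M | CC(C)CCNC1=CC(=O)C(O)=C(C[C@@]2(C)[C@@H]3CCCC(C)(C)C3=CC[C@@H]2C)C1=O | target

**Step count and risks**
Total steps: 13. Longest linear sequence: 11 (steps 1–3 and 6–13).

Steps most likely to fail:

1. Step 3 (slow conjugate addition to the hindered α-branched iminium ion, or poor facial selectivity). The fallback runs from 5 to 9 and makes the two bonds in separate, known operations with transfer of chirality. A vinylogous Mukaiyama aldol addition of 2,2-dimethyl-6-methylidene-4-(trimethylsilyloxy)-1,3-dioxine to 5 with Cu(OTf)2, Tol-BINAP and Bu4N[Ph3SiF2] (ligand enantiomer chosen for the R carbinol; acidic work-up) should give 6-[(2R)-2-(6,6-dimethylcyclohex-1-en-1-yl)-2-hydroxyethyl]-2,2-dimethyl-4H-1,3-dioxin-4-one F1. Heating in toluene at 110 °C expels acetone, and the acylketene is trapped by the hydroxyl group as (6R)-6-(6,6-dimethylcyclohex-1-en-1-yl)oxane-2,4-dione F2. Pd(PPh3)4 in THF should then effect a Tsuji–Trost-type decarboxylative allylic alkylation with ring contraction, ionisation and carbon attack each going with inversion so that the C–O configuration passes to C-8a, giving (8aS)-5,5-dimethyl-3,5,6,7,8,8a-hexahydronaphthalen-2(1H)-one F3. DBU in CH2Cl2 moves the double bond into conjugation and the route is rejoined at 9.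

2. Step 7 (poor or reversed facial selectivity when the quaternary centre is made). The fallback starts from 9 and reverses the order of the two alkylations. LDA/MeI first gives (1R,4aS,8aR)-1,5,5-trimethyl-4a,5,6,7,8,8a-hexahydronaphthalen-2(1H)-one F4, and the enolate of F4 is then alkylated with 13. If the second electrophile proves to enter cis rather than trans to H-8a, it is then the benzyl group that lands there. The route is rejoined at 15.

3. Step 8 (incomplete γ-deprotonation at the hindered C-4a–H, or reconjugation during the quench). The fallback starts from 15. Ketalisation with ethane-1,2-diol and PPTS in refluxing benzene with removal of water, in which the double bond leaves conjugation as is usual for enone ketals, should give (1S,8aR)-1,5,5-trimethyl-1-[(2,3,5,6-tetramethoxyphenyl)methyl]-3,5,6,7,8,8a-hexahydro-1H-spiro[naphthalene-2,2'-[1,3]dioxolane] F5. Hydrolysis with oxalic acid on wet silica gel (CH2Cl2, 23 °C) then releases the β,γ-unsaturated ketone, and the route is rejoined at 16.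

**Further compounds**
F1 | step 3 | 6-[(2R)-2-(6,6-dimethylcyclohex-1-en-1-yl)-2-hydroxyethyl]-2,2-dimethyl-4H-1,3-dioxin-4-one | CC1(C)OC(C[C@@H](O)C2=CCCCC2(C)C)=CC(=O)O1
F2 | step 3 | (6R)-6-(6,6-dimethylcyclohex-1-en-1-yl)oxane-2,4-dione | O=C1C[C@@H](OC(=O)C1)C1=CCCCC1(C)C
F3 | step 3 | (8aS)-5,5-dimethyl-3,5,6,7,8,8a-hexahydronaphthalen-2(1H)-one | O=C1CC=C2C(C)(C)CCC[C@H]2C1
F4 | step 7 | (1R,4aS,8aR)-1,5,5-trimethyl-4a,5,6,7,8,8a-hexahydronaphthalen-2(1H)-one | O=C1C=C[C@@H]2C(C)(C)CCC[C@H]2[C@H]1C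
F5 | step 8 | (1S,8aR)-1,5,5-trimethyl-1-[(2,3,5,6-tetramethoxyphenyl)methyl]-3,5,6,7,8,8a-hexahydro-1H-spiro[naphthalene-2,2'-[1,3]dioxolane] | COc1cc(OC)c(OC)c(C[C@@]2(C)[C@@H]3CCCC(C)(C)C3=CCC24OCCO4)c1OC
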